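The ratio of target to other capture product is what is asked of the ochre flask, which differs from the red run in holding half its first nucleophile.

| flask | substrate | first nucleophile | second nucleophile | remark | time |
|---|---|---|---|---|---|
| ochre | 0.71 M | 0.852 M | 0.923 M | the very flask that is asked about, followed so far |  |
| red | 0.71 M | 1.7 M | 0.923 M | run made earlier |  |
| flask | 0.71 M | 0.852 M | 0.923 M |  | 8.0 min |

ochre run (percent of the substrate charged)

| time / s | target / % | other capture product / % |
|---|---|---|
| 10.0 | 2.4 | 0.8 |
| 20.0 | 2.5 | 2.2 |
| 30.0 | 6.4 | 4.3 |
| 50.0 | 7.1 | 5.0 |
| 80.0 | 10.1 | 7.4 |
| 90.0 | 10.2 | 9.4 |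

red run (percent of the substrate charged)

| time / min | target / % | other capture product / % |
|---|---|---|
| 0.250 | 4.2 | 2.8 |
| 0.417 | 4.8 | 0.9 |
| 0.667 | 9.1 | 3.3 |
| 1.33 | 14.9 | 6.4 |
| 2.00 | 18.8 | 9.7 |
| 3.00 | 19.1 | 13.2 |

(scatter of a reading: 1 percentage point)

- the earlier runs were read with a standard deviation of 1 percentage point
- reactions considered so far: target <-> isomer of the product; intermediate -> solvolysis product; second nucleophile + intermediate -> other capture product; first nucleophile + intermediate -> target; first nucleophile -> decomposed reagent; substrate -> intermediate

* ratio of target to other capture product at 5.0 s
* ratio of target to other capture product at 50 s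
* ratio of target to other capture product at 8.0 min
* which of target and other capture product there is more of at 8.0 min

Both products come from one intermediate, so I divide each ratio by the ratio of the first nucleophile charge to the second and call the result the scaled ratio; I expect two flasks to share it at equal times. From the early ochre readings it is 1.68, the selectivity factor, and from the last red reading it is 0.786, lower, as first nucleophile decays.

The end state I expect has target stalled and other capture product still growing, so the ratio keeps falling. The last ochre reading therefore bounds the ochre ratio at 8.0 min from above by 1.09, and the red scaled ratio, put back on the ochre charges, tightens this to 0.725, which is lower. From below, I hold target at its last ochre reading and let other capture product keep its ochre pace, which gives 0.203; the longer red pace raises this to 0.290. I commit to the geometric middle, 0.458, so the scaled ratio at the latest time is 0.497.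

The forecast gives 1.27, 1.15 and 0.42, the last inside my bracket, with other capture product ahead, since “target stalls near 19% after 2 min while other keeps climbing almost linearly”.

The ochre flask gives 1.47, 1.19 and 0.481, the last inside the bracket, with other capture product ahead at 28.2% against 13.6% of target. At 8.00 min the ochre flask keeps 1.0% of its first nucleophile, and its scaled ratio is 0.521 against my 0.497.

    target ⇌ isomer of the product (K = 0.340, k = 2.80 × 10⁻⁴ s⁻¹)
    intermediate → solvolysis product (k = 0.260 s⁻¹)
    second nucleophile + intermediate → other capture product (k = 0.190 M⁻¹ s⁻¹)
    first nucleophile + intermediate → target (k = 0.310 M⁻¹ s⁻¹)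
    first nucleophile → decomposed reagent (k = 0.00870 s⁻¹)
    substrate → intermediate (k = 0.00490 s⁻¹)

Put on the neighbour flask with 1.6 M of second nucleophile, 0.497 gives 0.264, and that neighbour flask gives 0.282.

The runs were generated by integration with made-up constants; the scatter is artificial.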